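At the 25.0 h reading of the eta run I take from the two substrates the one number I carry to the new flask.

| setting | eta | flask |
|---|---|---|
| left-handed substrate | 0.068 M | 0.068 M |
| right-handed substrate | 0.068 M | 0.068 M |
| gas | 3.6 mM (held) | 3.6 mM (held) |
| free catalyst | 1.4 mM | 0.68 mM |
| impurity | 0.15 mM | 0.15 mM |
| remark | run made earlier |  |
| time |  | 6.0 d |

- eta (time / h: right-handed substrate / %, left-handed substrate / %, left-handed product / %): 3.00: 48.9, 42.5, 7.1; 6.00: 44.7, 36.2, 15.9; 10.0: 39.0, 26.3, 22.4; 15.0: 34.9, 18.2, 33.4; 25.0: 26.5, 8.0, 43.3; 40.0: 14.2, 2.3, 48.8

(each reading ± 1 percentage point)

- free catalyst is single-handed; left-handed substrate and right-handed substrate are mirror images of each other, charged as a racemate, each of them at the stated concentration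
- at the start none of the gas is in solution
- no earlier run changes the charge of free catalyst; that part of a forecast is a guess

* whether the excess of right-handed substrate over left-handed substrate among what is left of the two reaches 90% by 6.0 d (yes / no)
* the highest excess of right-handed substrate over left-handed substrate among what is left of the two up to 6.0 d

Each substrate starts at half of the charge. I take the fraction of its own start that each has kept and divide the logarithm for the left-handed substrate by that for the right-handed substrate. This is the selectivity factor, and it reads 2.89. I don't read it at 40.0 h, where the left-handed reading of 2.3% carries a scatter of 1 percentage point. The zero of the scale is a factor of 1, where the two fall together and the excess stays nil. Above it, if the right-handed substrate keeps a fraction x, the left-handed keeps x raised to the factor. So 90% asks that the right-handed substrate be down to 21.0% of its own charge.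

Between the last two readings of the eta run the right-handed substrate falls at 0.0416 h⁻¹, and by my estimate that slope, carried on, puts the mark at 47.3 h of eta time. The bench rule says that, with the rest of the charge held, half the catalyst means twice the time, so 6.0 d in the new flask counts as 69.9 h of eta time. The rule stops where the impurity takes a real share: impurity over catalyst is 10.7% in the eta run but 22.1% in the new flask. If each impurity removes one catalyst, which is my guess, the allowance shrinks to 61.1 h, still longer than the need. Carrying the same slope to that allowance, I estimate my own top at 96.5%.

The forecast answers yes with a top of 93%, lower than mine, and adds: “This is marginal: late-stage deactivation is the main risk.”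

The flask gives yes, with a top of 96.7%.

    reagent + free catalyst + right-handed substrate → free catalyst + right-handed product (k = 153 M⁻² min⁻¹)
    gas ⇌ reagent, rate k2*(csat - [reagent]) (kL = 0.0589 min⁻¹)
    reagent ⇌ dormant form (K = 7.30, k = 0.0243 min⁻¹)
    free catalyst + impurity → spent catalyst (k = 491 M⁻¹ min⁻¹)
    reagent + free catalyst + left-handed substrate → free catalyst + left-handed product (k = 424 M⁻² min⁻¹)

The new flask passes 90% at 4.45 d, with 9.48% of the whole charge still there as right-handed substrate. At 6.00 d the right-handed substrate stands at 10% of its own charge, and with the factor 2.89 that fraction gives an excess of 97.5%, against 96.7% in the flask.

The earlier runs and the new flask come from a simulation for substances that don't exist.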